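**Retrosynthetic overview**
- Target 28 ← global desilylation ← stereoretentive oxidation of the c7 pinacolboronate 26 (side chain numbered c1–c9 outward from C8 of the flavanone).
- Key disconnection: c5–c6 and c7–c8 are made together by a three-component conjunctive coupling of E-alkenyl bromide 18, vinyllithium 24 and arylethylboronate 22. The strategy rests on the c6H2–c7H(OH) two-carbon unit lying between the E c4=c5 alkene and the c8–c9 arylethyl chain; no ring is involved.
- 18 ← bromo-olefination of α-aryl aldehyde 17 ← catalytic α-arylation (sets c3) ← hydroboration/oxidation of homoallylic ether 10 ← asymmetric allylboration (sets c1) of 8-formylchromone 5.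
- Rings: ring A comes from acetophenone 1; pyranone ring C is closed first (step 1, chromone); ring B and C2 are added by rhodium-catalysed conjugate arylation (step 6); the two side-chain phenol rings are bought; no ring is formed after step 6.

Key step: step 15

Remarks: TBS = tert-butyldimethylsilyl, B(pin) = pinacolatoboryl. The c1 alcohol is made by aldehyde allylation and c3 by aldehyde α-arylation, so no step has to tell the flavanone ketone from a second aryl ketone. Assumption: the catalyst antipodes named in steps 4, 6, 10 and 15 follow the usual facial models for these reaction classes; if a sense were opposite on this substrate, the enantiomeric catalyst would be used with no other change.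

**Step 1**
Reactants: 1 2',4'-dihydroxy-6'-methoxyacetophenone
Product: 3 7-hydroxy-5-methoxy-4H-chromen-4-one, via enaminone 2 (not isolated)
Conditions: t-BuOCH(NMe2)2 (2.5 equiv), toluene, 80 °C; then conc. HCl, CH2Cl2, 40 °C
Reagents that add atoms: tert-butoxybis(dimethylamino)methane, CC(C)(C)OC(N(C)C)N(C)C
Why: Aminomethylenation of the methyl ketone gives enaminone 2, and acid then drives conjugate addition of the ortho-hydroxyl with loss of dimethylamine to close ring C (enaminone route to chromones); this aminal ester cannot O-methylate the free 4'-hydroxyl.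

**Step 2**
Reactants: 3 7-hydroxy-5-methoxy-4H-chromen-4-one
Product: 4 7-hydroxy-5-methoxy-4-oxo-4H-chromene-8-carbaldehyde
Conditions: MgCl2 (2 equiv), Et3N (4 equiv), (CH2O)n (6 equiv), MeCN, 80 °C; then 1 M HCl
Reagents that add atoms: formaldehyde (as paraformaldehyde), C=O
Why: Magnesium-mediated ortho-formylation of the phenoxide (Casnati–Skattebøl reaction) delivers formaldehyde within a magnesium chelate, and C8 is expected over C6 because it is the alpha-type position of the benzopyranone (as in 8-formylation of 7-hydroxycoumarins) and lies para to the 5-methoxy group.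

**Step 3**
Reactants: 4 7-hydroxy-5-methoxy-4-oxo-4H-chromene-8-carbaldehyde
Product: 5 5-methoxy-4-oxo-7-(TBSO)-4H-chromene-8-carbaldehyde
Conditions: TBSCl (1.3 equiv), imidazole (2.5 equiv), DMF, rt
Reagents that add atoms: tert-butyldimethylsilyl chloride, CC(C)(C)[Si](C)(C)Cl
Why: Imidazole-promoted silylation of the acidic, hydrogen-bonded phenol masks O7 before the carbonyl additions.

**Step 4**
Reactants: 5 5-methoxy-4-oxo-7-(TBSO)-4H-chromene-8-carbaldehyde
Product: 7 8-[(1S)-1-hydroxybut-3-en-1-yl]-5-methoxy-7-(TBSO)-4H-chromen-4-one, via pinacol borate ester 6 (not isolated)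
Conditions: allyl-B(pin) (1.5 equiv), (S)-TRIP [(S)-3,3'-bis(2,4,6-triisopropylphenyl)-1,1'-binaphthyl-2,2'-diyl hydrogen phosphate] (5 mol%), toluene, −30 °C; aqueous work-up
Reagents that add atoms: allylboronic acid pinacol ester, C=CCB1OC(C)(C)C(C)(C)O1
Why: Chiral phosphoric acid-catalysed allylboration runs through a closed chair transition state in which the acid hydrogen-bonds the boronate oxygen and the formyl hydrogen, so the allyl group should add to the Si face and set c1 as S; the vinylogous-ester carbonyl of the chromone does not react with allylboronates.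

**Step 5**
Reactants: 7 8-[(1S)-1-hydroxybut-3-en-1-yl]-5-methoxy-7-(TBSO)-4H-chromen-4-one
Product: 8 5-methoxy-7-(TBSO)-8-[(1S)-1-(TBSO)but-3-en-1-yl]-4H-chromen-4-one
Conditions: TBSOTf (1.5 equiv), 2,6-lutidine (3 equiv), CH2Cl2, −78 → 0 °C
Reagents that add atoms: tert-butyldimethylsilyl triflate, CC(C)(C)[Si](C)(C)OS(=O)(=O)C(F)(F)F
Why: Silyl triflate silylation under lutidine buffering is the standard way to protect a hindered secondary benzylic alcohol.

**Step 6**
Reactants: 8 5-methoxy-7-(TBSO)-8-[(1S)-1-(TBSO)but-3-en-1-yl]-4H-chromen-4-one; 9 [4-(TBSO)phenyl]boronic acid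
Product: 10 (2S)-5-methoxy-7-(TBSO)-8-[(1S)-1-(TBSO)but-3-en-1-yl]-2-[4-(TBSO)phenyl]chroman-4-one
Conditions: [Rh(OH)(cod)]2 (2.5 mol%), (S)-MeO-F12-BIPHEP [(S)-6,6'-dimethoxy-2,2'-bis[bis(3,4,5-trifluorophenyl)phosphino]-1,1'-biphenyl] (5.5 mol%), 9 (3 equiv), CH2Cl2/H2O (10:1), 20 °C
Reagents that add atoms: none
Why: Rhodium-catalysed asymmetric 1,4-addition of the arylboronic acid to the chromone (Hayashi–Miyaura reaction) adds aryl–rhodium to C2 from the face chosen by the bisphosphine, which sets C2 as S and installs ring B; the electron-poor ligand is the type known to overcome the low reactivity of chromones, and the terminal alkene and silyl ethers are inert.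

**Step 7**
Reactants: 10 (2S)-5-methoxy-7-(TBSO)-8-[(1S)-1-(TBSO)but-3-en-1-yl]-2-[4-(TBSO)phenyl]chroman-4-one
Product: 12 (2S)-8-[(1S)-4-hydroxy-1-(TBSO)butyl]-5-methoxy-7-(TBSO)-2-[4-(TBSO)phenyl]chroman-4-one, via B-alkyl-9-BBN adduct 11 (not isolated)
Conditions: 9-BBN (1.5 equiv), THF, 0 °C → rt; then NaBO3·4H2O, H2O, rt
Reagents that add atoms: sodium perborate tetrahydrate, [Na+].[O-]OB=O
Why: Anti-Markovnikov hydroboration of the terminal alkene with 9-BBN (Brown hydroboration) is much faster than reduction of the deactivated aryl ketone, and perborate then oxidises the primary C–B bond under mild conditions.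

**Step 8**
Reactants: 12 (2S)-8-[(1S)-4-hydroxy-1-(TBSO)butyl]-5-methoxy-7-(TBSO)-2-[4-(TBSO)phenyl]chroman-4-one
Product: 13 (4S)-4-[(2S)-5-methoxy-4-oxo-7-(TBSO)-2-[4-(TBSO)phenyl]chroman-8-yl]-4-(TBSO)butanal
Conditions: Dess–Martin periodinane (1.3 equiv), CH2Cl2, 0 °C → rt
Reagents that add atoms: none
Why: Dess–Martin oxidation converts the primary alcohol to the aldehyde under neutral conditions that leave the silyl ethers and the flavanone untouched.

**Step 9**
Reactants: 9 [4-(TBSO)phenyl]boronic acid; 14 (diacetoxyiodo)mesitylene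
Product: 16 [4-(TBSO)phenyl](2,4,6-trimethylphenyl)iodonium triflate, via iodonium tetrafluoroborate 15 (not isolated)
Conditions: BF3·OEt2 (2.5 equiv), CH2Cl2, −20 → 0 °C; then aqueous NaOTf
Reagents that add atoms: sodium triflate, [Na+].[O-]S(=O)(=O)C(F)(F)F
Why: Boron-to-iodine aryl transfer from the boronic acid to the Lewis acid-activated diacetoxyiodoarene gives the unsymmetrical diaryliodonium salt by ipso substitution, and salt metathesis supplies the weakly coordinating triflate; mesityl is the non-transferable group.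

**Step 10**
Reactants: 13 (4S)-4-[(2S)-5-methoxy-4-oxo-7-(TBSO)-2-[4-(TBSO)phenyl]chroman-8-yl]-4-(TBSO)butanal; 16 [4-(TBSO)phenyl](2,4,6-trimethylphenyl)iodonium triflate
Product: 17 (2S,4S)-4-[(2S)-5-methoxy-4-oxo-7-(TBSO)-2-[4-(TBSO)phenyl]chroman-8-yl]-4-(TBSO)-2-[4-(TBSO)phenyl]butanal
Conditions: 16 (2 equiv), CuBr (10 mol%), (2R,5R)-5-benzyl-2-tert-butyl-3-methylimidazolidin-4-one·CCl3CO2H (20 mol%), NaHCO3 (2 equiv), toluene/Et2O (2:1), 23 °C; short silica pad, used at once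
Reagents that add atoms: none
Why: In this copper/amine dual-catalysed enantioselective α-arylation of an aldehyde, the E-enamine formed with the imidazolidinone is arylated on its Re face by the aryl–copper species (trivalent copper) generated from CuBr and the iodonium salt, which sets c3 under catalyst control while the bulky mesityl group stays on iodine.

**Step 11**
Reactants: 17 (2S,4S)-4-[(2S)-5-methoxy-4-oxo-7-(TBSO)-2-[4-(TBSO)phenyl]chroman-8-yl]-4-(TBSO)-2-[4-(TBSO)phenyl]butanal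
Product: 18 (2S)-8-[(1S,3R,4E)-5-bromo-1-(TBSO)-3-[4-(TBSO)phenyl]pent-4-en-1-yl]-5-methoxy-7-(TBSO)-2-[4-(TBSO)phenyl]chroman-4-one
Conditions: CHBr3 (2.5 equiv), CrBr2 (8 equiv), THF, 0 °C → rt
Reagents that add atoms: bromoform, BrC(Br)Br
Why: In the Takai–Utimoto olefination the geminal dichromium species from bromoform and chromium dibromide adds only to the aldehyde and eliminates to the E-alkenyl bromide; the all-bromide system avoids halogen exchange and the non-basic medium should spare the α-aryl centre and the flavanone.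

**Step 12**
Reactants: 19 4-acetoxystyrene
Product: 21 tert-butyl(4-ethenylphenoxy)dimethylsilane, via 4-ethenylphenol 20 (not isolated)
Conditions: K2CO3 (cat.), MeOH, 0 °C; extractive work-up; TBSCl, imidazole, CH2Cl2, rt
Reagents that add atoms: tert-butyldimethylsilyl chloride, CC(C)(C)[Si](C)(C)Cl
Why: Transesterification of the aryl acetate with methanol followed by imidazole-promoted silylation protects the polymerisation-prone 4-vinylphenol without isolating it.

**Step 13**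
Reactants: 21 tert-butyl(4-ethenylphenoxy)dimethylsilane
Product: 22 2-{2-[4-(TBSO)phenyl]ethyl}-4,4,5,5-tetramethyl-1,3,2-dioxaborolane
Conditions: HB(pin) (1.2 equiv), [Ir(cod)Cl]2 (1.5 mol%), dppe (3 mol%), CH2Cl2, rt
Reagents that add atoms: pinacolborane, [H]B1OC(C)(C)C(C)(C)O1
Why: Iridium-catalysed hydroboration of a vinylarene with pinacolborane gives the linear (anti-Markovnikov) alkylboronate.

**Step 14**
Reactants: 23 tetraethenylstannane
Product: 24 ethenyllithium (vinyllithium)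
Conditions: n-BuLi (4 equiv), pentane, rt; solid filtered under Ar, washed with pentane, dissolved in Et2O and titrated
Reagents that add atoms: n-butyllithium, [Li]CCCC
Why: Tin–lithium exchange transfers the vinyl groups from tin to lithium and halide-free vinyllithium precipitates from pentane, which matters because halide ions inhibit the coupling.

**Step 15**
Reactants: 22 2-{2-[4-(TBSO)phenyl]ethyl}-4,4,5,5-tetramethyl-1,3,2-dioxaborolane; 24 ethenyllithium; 18 (2S)-8-[(1S,3R,4E)-5-bromo-1-(TBSO)-3-[4-(TBSO)phenyl]pent-4-en-1-yl]-5-methoxy-7-(TBSO)-2-[4-(TBSO)phenyl]chroman-4-one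
Product: 26 (2S)-5-methoxy-8-[(1S,3R,4E,7S)-7-B(pin)-1-(TBSO)-3,9-bis[4-(TBSO)phenyl]non-4-en-1-yl]-7-(TBSO)-2-[4-(TBSO)phenyl]chroman-4-one, via lithium vinylboronate complex 25 (not isolated)
Conditions: 22 (1.6 equiv), 24 (1.5 equiv), Et2O, 0 °C → rt; evaporate; then 18 (1.0 equiv), Pd(OAc)2 (3 mol%), (Sp,Sp)-MandyPhos [(Sp,Sp)-1,1'-bis[bis(4-methoxy-3,5-dimethylphenyl)phosphino]-2,2'-bis[(R)-α-(dimethylamino)benzyl]ferrocene] (3.6 mol%), KOTf (2 equiv), THF, 60 °C
Reagents that add atoms: none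
Why: Zerovalent palladium, formed from Pd(OAc)2 and the phosphine, adds oxidatively to the C–Br bond of 18, and triflate takes the place of bromide to give a cationic E-alkenylpalladium complex (divalent palladium). This complex binds the vinyl group of 25 and triggers a 1,2-metallate shift in which the arylethyl group moves from boron to the internal vinyl carbon (c7) anti to palladium while palladium bonds to c6; reductive elimination then forms c5–c6 with the E geometry kept and returns zerovalent palladium. The closest known reaction type is the palladium-catalysed enantioselective conjunctive cross-coupling of vinylboron ate complexes with alkenyl electrophiles and alkyl migrating groups, run with a triflate salt as halide scavenger. No ring is closed; the two new bonds are c5–c6 and c7–c8. The only new stereocentre, c7, is set as S by the chiral ferrocenyl bisphosphine, which selects the vinyl face that palladium binds, and the remote C2, c1 and c3 centres are not expected to override it. The step needs the metallate shift to win over direct Suzuki-type transmetallation and needs the flavanone to survive: the cationic palladium centre and the four-coordinate boronate favour the first, the unhindered E-disubstituted alkenyl bromide of 18 makes oxidative addition fast, and the ate complex is neither basic nor nucleophilic towards the aryl ketone provided vinyllithium is kept slightly below 22.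

**Step 16**
Reactants: 26 (2S)-5-methoxy-8-[(1S,3R,4E,7S)-7-B(pin)-1-(TBSO)-3,9-bis[4-(TBSO)phenyl]non-4-en-1-yl]-7-(TBSO)-2-[4-(TBSO)phenyl]chroman-4-one
Product: 27 (2S)-8-[(1S,3R,4E,7S)-7-hydroxy-1-(TBSO)-3,9-bis[4-(TBSO)phenyl]non-4-en-1-yl]-5-methoxy-7-(TBSO)-2-[4-(TBSO)phenyl]chroman-4-one
Conditions: NaBO3·4H2O (5 equiv), THF/H2O (1:1), rt
Reagents that add atoms: sodium perborate tetrahydrate, [Na+].[O-]OB=O
Why: Perborate oxidation of the secondary alkylboronate proceeds by 1,2-migration of carbon from boron to oxygen with retention, so c7 keeps its configuration, and the mildly basic medium should spare the flavanone.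

**Step 17**
Reactants: 27 (2S)-8-[(1S,3R,4E,7S)-7-hydroxy-1-(TBSO)-3,9-bis[4-(TBSO)phenyl]non-4-en-1-yl]-5-methoxy-7-(TBSO)-2-[4-(TBSO)phenyl]chroman-4-one
Product: 28 (2S)-8-[(1S,3R,4E,7S)-1,7-dihydroxy-3,9-bis(4-hydroxyphenyl)non-4-en-1-yl]-7-hydroxy-2-(4-hydroxyphenyl)-5-methoxy-2,3-dihydro-4H-chromen-4-one
Conditions: TBAF (8 equiv), AcOH (8 equiv), THF, 0 °C → rt
Reagents that add atoms: none
Why: Fluoride cleaves the four aryl silyl ethers and the benzylic one, and the acetic acid buffer keeps the phenols protonated so that retro-oxa-Michael opening of the flavanone (and thus racemisation at C2) and ionisation at c1 should be avoided.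

**Compound list**
1 | 2',4'-dihydroxy-6'-methoxyacetophenone | CC(=O)c1c(O)cc(O)cc1OC | starting material
2 | (E)-1-(2,4-dihydroxy-6-methoxyphenyl)-3-(dimethylamino)prop-2-en-1-one | COc1cc(O)cc(O)c1C(=O)/C=C/N(C)C | intermediate
3 | 7-hydroxy-5-methoxy-4H-chromen-4-one | COc1cc(O)cc2occc(=O)c12 | intermediate
4 | 7-hydroxy-5-methoxy-4-oxo-4H-chromene-8-carbaldehyde | COc1cc(O)c(C=O)c2occc(=O)c12 | intermediate
5 | 5-methoxy-4-oxo-7-(TBSO)-4H-chromene-8-carbaldehyde | COc1cc(O[Si](C)(C)C(C)(C)C)c(C=O)c2occc(=O)c12 | intermediate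
6 | pinacol borate ester of alcohol 7 (c1 S) | COc1cc(O[Si](C)(C)C(C)(C)C)c([C@@H](OB3OC(C)(C)C(C)(C)O3)CC=C)c2occc(=O)c12 | intermediate
7 | 8-[(1S)-1-hydroxybut-3-en-1-yl]-5-methoxy-7-(TBSO)-4H-chromen-4-one | COc1cc(O[Si](C)(C)C(C)(C)C)c([C@@H](O)CC=C)c2occc(=O)c12 | intermediate
8 | 5-methoxy-7-(TBSO)-8-[(1S)-1-(TBSO)but-3-en-1-yl]-4H-chromen-4-one | COc1cc(O[Si](C)(C)C(C)(C)C)c([C@@H](O[Si](C)(C)C(C)(C)C)CC=C)c2occc(=O)c12 | intermediate
9 | [4-(TBSO)phenyl]boronic acid | OB(O)c1ccc(O[Si](C)(C)C(C)(C)C)cc1 | starting material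
10 | (2S)-5-methoxy-7-(TBSO)-8-[(1S)-1-(TBSO)but-3-en-1-yl]-2-[4-(TBSO)phenyl]chroman-4-one | COc1cc(O[Si](C)(C)C(C)(C)C)c([C@@H](O[Si](C)(C)C(C)(C)C)CC=C)c2c1C(=O)C[C@@H](c1ccc(O[Si](C)(C)C(C)(C)C)cc1)O2 | intermediate
11 | B-alkyl-9-borabicyclo[3.3.1]nonane adduct of 10 (boron on the terminal carbon) | COc1cc(O[Si](C)(C)C(C)(C)C)c([C@@H](O[Si](C)(C)C(C)(C)C)CCCB3C4CCCC3CCC4)c2c1C(=O)C[C@@H](c1ccc(O[Si](C)(C)C(C)(C)C)cc1)O2 | intermediate
12 | (2S)-8-[(1S)-4-hydroxy-1-(TBSO)butyl]-5-methoxy-7-(TBSO)-2-[4-(TBSO)phenyl]chroman-4-one | COc1cc(O[Si](C)(C)C(C)(C)C)c([C@@H](O[Si](C)(C)C(C)(C)C)CCCO)c2c1C(=O)C[C@@H](c1ccc(O[Si](C)(C)C(C)(C)C)cc1)O2 | intermediate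
13 | (4S)-4-[(2S)-5-methoxy-4-oxo-7-(TBSO)-2-[4-(TBSO)phenyl]chroman-8-yl]-4-(TBSO)butanal | COc1cc(O[Si](C)(C)C(C)(C)C)c([C@@H](O[Si](C)(C)C(C)(C)C)CCC=O)c2c1C(=O)C[C@@H](c1ccc(O[Si](C)(C)C(C)(C)C)cc1)O2 | intermediate
14 | (diacetoxyiodo)mesitylene | CC(=O)OI(OC(C)=O)c1c(C)cc(C)cc1C | starting material
15 | [4-(TBSO)phenyl](2,4,6-trimethylphenyl)iodonium tetrafluoroborate | Cc1cc(C)c([I+]c2ccc(O[Si](C)(C)C(C)(C)C)cc2)c(C)c1.F[B-](F)(F)F | intermediate
16 | [4-(TBSO)phenyl](2,4,6-trimethylphenyl)iodonium triflate | Cc1cc(C)c([I+]c2ccc(O[Si](C)(C)C(C)(C)C)cc2)c(C)c1.[O-]S(=O)(=O)C(F)(F)F | intermediate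
17 | (2S,4S)-4-[(2S)-5-methoxy-4-oxo-7-(TBSO)-2-[4-(TBSO)phenyl]chroman-8-yl]-4-(TBSO)-2-[4-(TBSO)phenyl]butanal | COc1cc(O[Si](C)(C)C(C)(C)C)c([C@@H](O[Si](C)(C)C(C)(C)C)C[C@H](C=O)c3ccc(O[Si](C)(C)C(C)(C)C)cc3)c2c1C(=O)C[C@@H](c1ccc(O[Si](C)(C)C(C)(C)C)cc1)O2 | intermediate
18 | (2S)-8-[(1S,3R,4E)-5-bromo-1-(TBSO)-3-[4-(TBSO)phenyl]pent-4-en-1-yl]-5-methoxy-7-(TBSO)-2-[4-(TBSO)phenyl]chroman-4-one | COc1cc(O[Si](C)(C)C(C)(C)C)c([C@@H](O[Si](C)(C)C(C)(C)C)C[C@H](/C=C/Br)c2ccc(O[Si](C)(C)C(C)(C)C)cc2)c2c1C(=O)C[C@@H](c1ccc(O[Si](C)(C)C(C)(C)C)cc1)O2 | intermediate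
19 | 4-acetoxystyrene | CC(=O)Oc1ccc(C=C)cc1 | starting material
20 | 4-ethenylphenol | Oc1ccc(C=C)cc1 | intermediate
21 | tert-butyl(4-ethenylphenoxy)dimethylsilane | C=Cc1ccc(O[Si](C)(C)C(C)(C)C)cc1 | intermediate
22 | 2-{2-[4-(TBSO)phenyl]ethyl}-4,4,5,5-tetramethyl-1,3,2-dioxaborolane | CC1(C)OB(CCc2ccc(O[Si](C)(C)C(C)(C)C)cc2)OC1(C)C | intermediate
23 | tetraethenylstannane | C=C[Sn](C=C)(C=C)C=C | starting material
24 | ethenyllithium | [Li]C=C | intermediate
25 | lithium ethenyl{2-[4-(TBSO)phenyl]ethyl}(pinacolato)borate | [Li+].C=C[B-]1(CCc2ccc(O[Si](C)(C)C(C)(C)C)cc2)OC(C)(C)C(C)(C)O1 | intermediate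
26 | (2S)-5-methoxy-8-[(1S,3R,4E,7S)-7-B(pin)-1-(TBSO)-3,9-bis[4-(TBSO)phenyl]non-4-en-1-yl]-7-(TBSO)-2-[4-(TBSO)phenyl]chroman-4-one | COc1cc(O[Si](C)(C)C(C)(C)C)c([C@@H](O[Si](C)(C)C(C)(C)C)C[C@H](/C=C/C[C@@H](B3OC(C)(C)C(C)(C)O3)CCc3ccc(O[Si](C)(C)C(C)(C)C)cc3)c3ccc(O[Si](C)(C)C(C)(C)C)cc3)c2c1C(=O)C[C@@H](c1ccc(O[Si](C)(C)C(C)(C)C)cc1)O2 | intermediate
27 | (2S)-8-[(1S,3R,4E,7S)-7-hydroxy-1-(TBSO)-3,9-bis[4-(TBSO)phenyl]non-4-en-1-yl]-5-methoxy-7-(TBSO)-2-[4-(TBSO)phenyl]chroman-4-one | COc1cc(O[Si](C)(C)C(C)(C)C)c([C@@H](O[Si](C)(C)C(C)(C)C)C[C@H](/C=C/C[C@@H](O)CCc3ccc(O[Si](C)(C)C(C)(C)C)cc3)c3ccc(O[Si](C)(C)C(C)(C)C)cc3)c2c1C(=O)C[C@@H](c1ccc(O[Si](C)(C)C(C)(C)C)cc1)O2 | intermediate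
28 | (2S)-8-[(1S,3R,4E,7S)-1,7-dihydroxy-3,9-bis(4-hydroxyphenyl)non-4-en-1-yl]-7-hydroxy-2-(4-hydroxyphenyl)-5-methoxy-2,3-dihydro-4H-chromen-4-one (CNP0415883.1) | COc1cc(O)c([C@@H](O)C[C@H](/C=C/C[C@@H](O)CCc2ccc(O)cc2)c2ccc(O)cc2)c2c1C(=O)C[C@@H](c1ccc(O)cc1)O2 | target

**Step count and risks**
Total step count: 17. Longest linear sequence: 13 steps (steps 1–8, 10, 11, 15, 16, 17).

Steps most likely to fail:

1. Step 15 (conjunctive coupling). Direct Suzuki-type transfer of the vinyl or arylethyl group may compete with the metallate shift, residual bromide may slow the catalyst, the flavanone may open if any free organolithium or base is present, and the nearby c3 centre may erode ligand control at c7. The fallback builds the c4=c5 alkene by cross-metathesis and sets c7 beforehand in a small fragment. It sets out from aldehyde 17, which is methylenated selectively at the aldehyde (CH2I2, Zn, Ti(OiPr)4, THF) to the terminal alkene (2S)-5-methoxy-7-(TBSO)-8-[(1S,3R)-1-(TBSO)-3-[4-(TBSO)phenyl]pent-4-en-1-yl]-2-[4-(TBSO)phenyl]chroman-4-one F1. In parallel, commercial methyl 3-(4-hydroxyphenyl)propanoate is silylated (TBSCl, imidazole) to methyl 3-[4-(TBSO)phenyl]propanoate F2, reduced (i-Bu2AlH, −78 °C) to 3-[4-(TBSO)phenyl]propanal F3 and allylated with (+)-B-allyldiisopinocampheylborane (Brown allylation) to (3S)-1-[4-(TBSO)phenyl]hex-5-en-3-ol F4. Cross-metathesis of F1 with F4 (second-generation Hoveyda–Grubbs catalyst, CH2Cl2, 40 °C) should give the E-alkene and comes back to the route at alcohol 27.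

2. Step 10 (α-arylation). Enamine formation may be slow with the bulky γ-branched aldehyde, the electron-rich ring A may be arylated in competition, and the α-aryl aldehyde may racemise through the enamine. The fallback brings the aryl group in as part of the allyl unit and sets c3 by catalytic asymmetric hydroboration. It sets out from aldehyde 5: (S)-TRIP-catalysed allylboration with 2-bromoallylboronic acid pinacol ester gives 8-[(1S)-3-bromo-1-hydroxybut-3-en-1-yl]-5-methoxy-7-(TBSO)-4H-chromen-4-one F5, and silylation (TBSOTf, 2,6-lutidine) gives its TBS ether F6. Suzuki–Miyaura coupling of F6 with boronic acid 9 (Pd(dppf)Cl2, K3PO4, THF/H2O, 40 °C) gives the 1,1-disubstituted styrene 5-methoxy-7-(TBSO)-8-[(1S)-1-(TBSO)-3-[4-(TBSO)phenyl]but-3-en-1-yl]-4H-chromen-4-one F7, and rhodium-catalysed 1,4-arylation with 9 as in step 6 gives the flavanone F8. Copper-catalysed enantioselective protoboration of the styrene (CuCl, chiral N-heterocyclic carbene ligand, B2(pin)2, MeOH) gives the primary pinacolboronate F9 with c3 set by the ligand, perborate oxidation gives the primary alcohol F10, and Dess–Martin oxidation comes back to the route at aldehyde 17.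

3. Step 2 (formylation). Attack at C6 instead of C8, or a sluggish reaction of the weakly nucleophilic pyranone-conjugated phenoxide, would cost material at the start. The fallback places the carbon at C8 by a sigmatropic shift. It sets out from chromone 3: O-allylation (allyl bromide, K2CO3, acetone) gives 7-(allyloxy)-5-methoxy-4H-chromen-4-one F11, and aromatic Claisen rearrangement (N,N-diethylaniline, 190 °C) gives 8-allyl-7-hydroxy-5-methoxy-4H-chromen-4-one F12. Alkene isomerisation (RuHCl(CO)(PPh3)3, toluene, 80 °C) gives 7-hydroxy-5-methoxy-8-[(E)-prop-1-en-1-yl]-4H-chromen-4-one F13, and Lemieux–Johnson cleavage (OsO4 cat., NaIO4, 2,6-lutidine, dioxane/H2O) comes back to the route at aldehyde 4.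

**Further compounds**
F1 | step 15 | (2S)-5-methoxy-7-(TBSO)-8-[(1S,3R)-1-(TBSO)-3-[4-(TBSO)phenyl]pent-4-en-1-yl]-2-[4-(TBSO)phenyl]chroman-4-one | COc1cc(O[Si](C)(C)C(C)(C)C)c([C@@H](O[Si](C)(C)C(C)(C)C)C[C@H](C=C)c2ccc(O[Si](C)(C)C(C)(C)C)cc2)c2c1C(=O)C[C@@H](c1ccc(O[Si](C)(C)C(C)(C)C)cc1)O2
F2 | step 15 | methyl 3-[4-(TBSO)phenyl]propanoate | COC(=O)CCc1ccc(O[Si](C)(C)C(C)(C)C)cc1
F3 | step 15 | 3-[4-(TBSO)phenyl]propanal | O=CCCc1ccc(O[Si](C)(C)C(C)(C)C)cc1
F4 | step 15 | (3S)-1-[4-(TBSO)phenyl]hex-5-en-3-ol | C=CC[C@@H](O)CCc1ccc(O[Si](C)(C)C(C)(C)C)cc1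
F5 | step 10 | 8-[(1S)-3-bromo-1-hydroxybut-3-en-1-yl]-5-methoxy-7-(TBSO)-4H-chromen-4-one | COc1cc(O[Si](C)(C)C(C)(C)C)c([C@@H](O)CC(Br)=C)c2occc(=O)c12
F6 | step 10 | 8-[(1S)-3-bromo-1-(TBSO)but-3-en-1-yl]-5-methoxy-7-(TBSO)-4H-chromen-4-one | COc1cc(O[Si](C)(C)C(C)(C)C)c([C@@H](O[Si](C)(C)C(C)(C)C)CC(Br)=C)c2occc(=O)c12
F7 | step 10 | 5-methoxy-7-(TBSO)-8-[(1S)-1-(TBSO)-3-[4-(TBSO)phenyl]but-3-en-1-yl]-4H-chromen-4-one | COc1cc(O[Si](C)(C)C(C)(C)C)c([C@@H](O[Si](C)(C)C(C)(C)C)CC(=C)c3ccc(O[Si](C)(C)C(C)(C)C)cc3)c2occc(=O)c12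
F8 | step 10 | (2S)-5-methoxy-7-(TBSO)-8-[(1S)-1-(TBSO)-3-[4-(TBSO)phenyl]but-3-en-1-yl]-2-[4-(TBSO)phenyl]chroman-4-one | COc1cc(O[Si](C)(C)C(C)(C)C)c([C@@H](O[Si](C)(C)C(C)(C)C)CC(=C)c3ccc(O[Si](C)(C)C(C)(C)C)cc3)c2c1C(=O)C[C@@H](c1ccc(O[Si](C)(C)C(C)(C)C)cc1)O2
F9 | step 10 | (2S)-8-[(1S,3S)-4-B(pin)-1-(TBSO)-3-[4-(TBSO)phenyl]butyl]-5-methoxy-7-(TBSO)-2-[4-(TBSO)phenyl]chroman-4-one | COc1cc(O[Si](C)(C)C(C)(C)C)c([C@@H](O[Si](C)(C)C(C)(C)C)C[C@H](CB3OC(C)(C)C(C)(C)O3)c3ccc(O[Si](C)(C)C(C)(C)C)cc3)c2c1C(=O)C[C@@H](c1ccc(O[Si](C)(C)C(C)(C)C)cc1)O2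
F10 | step 10 | (2S)-8-[(1S,3S)-4-hydroxy-1-(TBSO)-3-[4-(TBSO)phenyl]butyl]-5-methoxy-7-(TBSO)-2-[4-(TBSO)phenyl]chroman-4-one | COc1cc(O[Si](C)(C)C(C)(C)C)c([C@@H](O[Si](C)(C)C(C)(C)C)C[C@H](CO)c3ccc(O[Si](C)(C)C(C)(C)C)cc3)c2c1C(=O)C[C@@H](c1ccc(O[Si](C)(C)C(C)(C)C)cc1)O2
F11 | step 2 | 7-(allyloxy)-5-methoxy-4H-chromen-4-one | COc1cc(OCC=C)cc2occc(=O)c12
F12 | step 2 | 8-allyl-7-hydroxy-5-methoxy-4H-chromen-4-one | COc1cc(O)c(CC=C)c2occc(=O)c12
F13 | step 2 | 7-hydroxy-5-methoxy-8-[(E)-prop-1-en-1-yl]-4H-chromen-4-one | COc1cc(O)c(/C=C/C)c2occc(=O)c12
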